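## Retrosynthetic overview

1. Numbering used below: oxolane O1, C2 (pentyl), C3 (OH), C4 (CH2), C5 (side chain); C1′ is the acyloxy carbon, C2′ the next chain carbon. Endgame: C3–O deprotection ⇐ C1′ laurate ⇐ C2′–C3′ bond by copper-catalysed opening of a C1′/C2′ oxirane with an oct-7-enyl Grignard reagent.
2. The oxolane, the only ring of the target, is closed at C4–C5: ring-closing metathesis of an enol ether with a vinyl group gives a 4,5-dihydrofuran, which is reduced in the same flask, the hydride setting C5.
3. Enabling feature: C5 is bonded to the ring oxygen O1 and to the unsubstituted C4H2. O1–C5 can therefore be laid down as the acyl–oxygen bond of an ester (C5 = carbonyl carbon, then C=CH2) and C4 as the CH of a vinyl group on C3; the C3 oxygen, 1,3 to C5 across C4, then steers the hydride.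
4. The ester comes from a homoallylic alcohol and D-glyceric acid acetonide (chiral pool): the carboxyl carbon becomes ring carbon C5, C2 of the acid becomes C1′ and C3 becomes C2′; the carbonyl oxygen and the added methylidene carbon are excised on the way.
5. The alcohol (C2 and C3 stereocentres) comes from hexanal by asymmetric (Z)-γ-alkoxyallylboration. Ring order: dioxolane (from the pool, opened in step 6), oxolane (step 5), oxirane (made in step 7, opened in step 8).

Key step: step 5

Remark: the borane from (+)-Ipc2BOMe, i.e. from (−)-α-pinene, is taken to give the (3S,4S) adduct by analogy with the facial preference of the parent allylborane; should the opposite hold, the antipodal borane is used.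

## Route

Step 1
Reactants: 1 hexanal; 2 3-(methoxymethoxy)prop-1-ene (allyl methoxymethyl ether)
Product: 4 (3S,4S)-3-(methoxymethoxy)non-1-en-4-ol, via (Z)-γ-(methoxymethoxy)allyl-diisopinocampheylborane 3 (not isolated)
Conditions: 2, s-BuLi, THF, −78 °C; (+)-Ipc2BOMe; BF3·OEt2; 1, −78 °C → rt; NaOH, H2O2
Reagents that add atoms: none
Why: Brown asymmetric alkoxyallylboration, in which the (Z)-γ-alkoxyallylborane adds through a closed chair transition state so that the Z geometry should give the syn (3,4-threo) relationship and the isopinocampheyl groups the (3S,4S) absolute configuration, the new hydroxyl being left free next to an already protected one.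

Step 2
Reactants: 5 methyl (4R)-2,2-dimethyl-1,3-dioxolane-4-carboxylate
Product: 6 potassium (4R)-2,2-dimethyl-1,3-dioxolane-4-carboxylate
Conditions: KOH (1.0 equiv), MeOH–H2O, 0 °C → rt; evaporation
Reagents that add atoms: potassium hydroxide, [K+].[OH-]
Why: Ester saponification to the carboxylate salt avoids the acid-labile free acid, and one equivalent of hydroxide at low temperature should leave the α-alkoxy stereocentre untouched.

Step 3
Reactants: 4 (3S,4S)-3-(methoxymethoxy)non-1-en-4-ol; 6 potassium (4R)-2,2-dimethyl-1,3-dioxolane-4-carboxylate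
Product: 7 (3S,4S)-3-(methoxymethoxy)non-1-en-4-yl (4R)-2,2-dimethyl-1,3-dioxolane-4-carboxylate
Conditions: 2,4,6-Cl3C6H2COCl, Et3N, THF, rt; then 4, DMAP, toluene, rt
Reagents that add atoms: none
Why: Yamaguchi esterification through the mixed 2,4,6-trichlorobenzoic anhydride should acylate the hindered secondary alcohol without breaking its C–O bond, so no stereocentre is formed or inverted.

Step 4
Reactants: 7 (3S,4S)-3-(methoxymethoxy)non-1-en-4-yl (4R)-2,2-dimethyl-1,3-dioxolane-4-carboxylate
Product: 8 (4R)-4-(1-{[(3S,4S)-3-(methoxymethoxy)non-1-en-4-yl]oxy}ethenyl)-2,2-dimethyl-1,3-dioxolane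
Conditions: Cp2TiMe2 (3 equiv), toluene, 65 °C, dark
Reagents that add atoms: dimethyltitanocene Cp2TiMe2, [CH3-].[CH3-].[Ti+4].c1cc[cH-]c1.c1cc[cH-]c1
Why: Petasis methylenation (carbonyl olefination by a titanium methylidene) should turn the ester C=O into the 1,1-disubstituted enol ether under non-basic conditions that leave the adjacent stereocentre, both acetals and the vinyl group intact.

Step 5
Reactants: 8 (4R)-4-(1-{[(3S,4S)-3-(methoxymethoxy)non-1-en-4-yl]oxy}ethenyl)-2,2-dimethyl-1,3-dioxolane
Product: 10 (4R)-4-[(2R,4S,5S)-4-(methoxymethoxy)-5-pentyloxolan-2-yl]-2,2-dimethyl-1,3-dioxolane, via dihydrofuran 9 (not isolated)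
Conditions: RuCl2(=CHPh)(H2IMes)(PCy3) (second-generation Grubbs catalyst, 10 mol %), toluene, 70 °C; then CH2Cl2, Et3SiH, CF3CO2H, −40 °C
Reagents that add atoms: none
Why: The ruthenium alkylidene should load at the monosubstituted vinyl group and ring-close onto the 1,1-disubstituted enol ether with loss of ethylene, forming the C4–C5 bond as the C=C of a 4,5-dihydrofuran (enol ether ring-closing metathesis, the known ester methylenation/metathesis route to C1-substituted glycals). CF3CO2H then protonates C4 of this cyclic enol ether and Et3SiH reduces the resulting oxocarbenium ion at C5 (ionic hydrogenation, as used for 2-deoxy-C-furanoside ketals). The oxolane is the only ring closed; it closes as a five-membered cycloalkene by joining the internal vinyl carbon (C4) to the former carbonyl carbon (C5), and the metathesis itself creates no stereocentre. The new stereocentre C5 is controlled by the C3 methoxymethoxy group: the ring oxocarbenium ion should react through the envelope in which this alkoxy group is pseudoaxial (its cis neighbour, the C2 pentyl group, then pseudoequatorial), and hydride enters on the inside face, cis to the C3 oxygen, so that the side chain ends trans to both ring substituents (5R). The step needs ring closure in preference to intermolecular metathesis and C-protonation of the enol ether in preference to ionisation of the acetals; the absence of any other alkene in the substrate, the far higher basicity of the enol ether carbon, the low temperature and the excess of silane should secure this.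

Step 6
Reactants: 10 (4R)-4-[(2R,4S,5S)-4-(methoxymethoxy)-5-pentyloxolan-2-yl]-2,2-dimethyl-1,3-dioxolane
Product: 11 (1R)-1-[(2R,4S,5S)-4-(methoxymethoxy)-5-pentyloxolan-2-yl]ethane-1,2-diol
Conditions: AcOH–H2O (4:1), 40 °C
Reagents that add atoms: none
Why: Acid-catalysed acetonide hydrolysis should cleave the cyclic ketal much faster than the methoxymethyl ether, and no stereocentre takes part.

Step 7
Reactants: 11 (1R)-1-[(2R,4S,5S)-4-(methoxymethoxy)-5-pentyloxolan-2-yl]ethane-1,2-diol
Product: 12 (2S,3S,5R)-3-(methoxymethoxy)-5-[(2R)-oxiran-2-yl]-2-pentyloxolane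
Conditions: NaH, N-tosylimidazole, THF, 0 °C → rt
Reagents that add atoms: none
Why: One-pot epoxide formation from a 1,2-diol (selective primary tosylation, then intramolecular Williamson displacement by the secondary alkoxide) never breaks the C1′–O bond, so its configuration should be retained.

Step 8
Reactants: 12 (2S,3S,5R)-3-(methoxymethoxy)-5-[(2R)-oxiran-2-yl]-2-pentyloxolane; 13 8-bromooct-1-ene
Product: 15 (1R)-1-[(2R,4S,5S)-4-(methoxymethoxy)-5-pentyloxolan-2-yl]dec-9-en-1-ol, via oct-7-en-1-ylmagnesium bromide 14 (not isolated)
Conditions: 13, Mg, THF; then CuI (10 mol %), 12, THF, −30 → 0 °C; aqueous work-up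
Reagents that add atoms: none
Why: Copper-catalysed Grignard opening of a terminal epoxide at its unsubstituted carbon (SN2) should form the C2′–C3′ bond and release the C1′ hydroxyl with its configuration unchanged.

Step 9
Reactants: 15 (1R)-1-[(2R,4S,5S)-4-(methoxymethoxy)-5-pentyloxolan-2-yl]dec-9-en-1-ol
Product: 16 (1R)-1-[(2R,4S,5S)-4-(methoxymethoxy)-5-pentyloxolan-2-yl]dec-9-en-1-yl dodecanoate
Conditions: C11H23COCl, pyridine, DMAP (cat.), CH2Cl2, 0 °C → rt
Reagents that add atoms: dodecanoyl chloride (lauroyl chloride), CCCCCCCCCCCC(=O)Cl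
Why: DMAP-catalysed acylation of the only free hydroxyl by the acid chloride should install the laurate without touching any stereocentre.

Step 10
Reactants: 16 (1R)-1-[(2R,4S,5S)-4-(methoxymethoxy)-5-pentyloxolan-2-yl]dec-9-en-1-yl dodecanoate
Product: 17 (1R)-1-[(2R,4S,5S)-4-hydroxy-5-pentyloxolan-2-yl]dec-9-en-1-yl dodecanoate (CNP0219213.1)
Conditions: ZnBr2, n-PrSH, CH2Cl2, 0 °C
Reagents that add atoms: none
Why: Lewis acid/thiol cleavage of the methoxymethyl ether (transfer of the methoxymethyl group to sulfur) should be selective over the ester, the terminal alkene and the ring ether, and the trans disposition of the two oxygens across the ring should exclude acyl migration.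

## Compound list

1 | hexanal | CCCCCC=O | starting material
2 | 3-(methoxymethoxy)prop-1-ene | C=CCOCOC | starting material
3 | [(Z)-3-(methoxymethoxy)prop-2-en-1-yl]diisopinocampheylborane (from (−)-α-pinene) | COCO/C=C\CB([C@H]1C[C@H]2C[C@@H]([C@@H]1C)C2(C)C)[C@H]3C[C@H]4C[C@@H]([C@@H]3C)C4(C)C | intermediate
4 | (3S,4S)-3-(methoxymethoxy)non-1-en-4-ol | C=C[C@H](OCOC)[C@H](CCCCC)O | intermediate
5 | methyl (4R)-2,2-dimethyl-1,3-dioxolane-4-carboxylate | COC(=O)[C@H]1COC(C)(C)O1 | starting material
6 | potassium (4R)-2,2-dimethyl-1,3-dioxolane-4-carboxylate | [K+].[O-]C(=O)[C@H]1COC(C)(C)O1 | intermediate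
7 | (3S,4S)-3-(methoxymethoxy)non-1-en-4-yl (4R)-2,2-dimethyl-1,3-dioxolane-4-carboxylate | C=C[C@H](OCOC)[C@H](CCCCC)OC(=O)[C@H]1COC(C)(C)O1 | intermediate
8 | (4R)-4-(1-{[(3S,4S)-3-(methoxymethoxy)non-1-en-4-yl]oxy}ethenyl)-2,2-dimethyl-1,3-dioxolane | C=C[C@H](OCOC)[C@H](CCCCC)OC(=C)[C@H]1COC(C)(C)O1 | intermediate
9 | (4R)-4-[(4S,5S)-4-(methoxymethoxy)-5-pentyl-4,5-dihydrofuran-2-yl]-2,2-dimethyl-1,3-dioxolane | CCCCC[C@@H]1OC(=C[C@@H]1OCOC)[C@H]2COC(C)(C)O2 | intermediate
10 | (4R)-4-[(2R,4S,5S)-4-(methoxymethoxy)-5-pentyloxolan-2-yl]-2,2-dimethyl-1,3-dioxolane | CCCCC[C@@H]1O[C@H](C[C@@H]1OCOC)[C@H]2COC(C)(C)O2 | intermediate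
11 | (1R)-1-[(2R,4S,5S)-4-(methoxymethoxy)-5-pentyloxolan-2-yl]ethane-1,2-diol | CCCCC[C@@H]1O[C@H](C[C@@H]1OCOC)[C@H](O)CO | intermediate
12 | (2S,3S,5R)-3-(methoxymethoxy)-5-[(2R)-oxiran-2-yl]-2-pentyloxolane | CCCCC[C@@H]1O[C@H](C[C@@H]1OCOC)[C@H]2CO2 | intermediate
13 | 8-bromooct-1-ene | C=CCCCCCCBr | starting material
14 | oct-7-en-1-ylmagnesium bromide | C=CCCCCCC[Mg]Br | intermediate
15 | (1R)-1-[(2R,4S,5S)-4-(methoxymethoxy)-5-pentyloxolan-2-yl]dec-9-en-1-ol | CCCCC[C@@H]1O[C@H](C[C@@H]1OCOC)[C@H](O)CCCCCCCC=C | intermediate
16 | (1R)-1-[(2R,4S,5S)-4-(methoxymethoxy)-5-pentyloxolan-2-yl]dec-9-en-1-yl dodecanoate | CCCCC[C@@H]1O[C@H](C[C@@H]1OCOC)[C@H](OC(=O)CCCCCCCCCCC)CCCCCCCC=C | intermediate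
17 | (1R)-1-[(2R,4S,5S)-4-hydroxy-5-pentyloxolan-2-yl]dec-9-en-1-yl dodecanoate (CNP0219213.1) | C=CCCCCCCC[C@@H](OC(=O)CCCCCCCCCCC)[C@H]1C[C@H](O)[C@H](CCCCC)O1 | target

## Step count and risks

Total step count: 10. Longest linear sequence: 9 steps (steps 1 and 3 to 10, from hexanal); step 2 is a one-step side branch.

**Step 5 (key step).** Several processes may go wrong:
- ring closure onto the hindered 1,1-disubstituted enol ether may be slow and give way to ruthenium-hydride isomerisation;
- under acid, the allylic C3 oxygen may ionise (Ferrier-type) with aromatisation of the ring;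
- the oxocarbenium ion may lose a proton towards C1′ and scramble that centre;
- the acetonide may be partly lost, or facial selectivity of hydride delivery may be poor.

The fallback sets out from 8 and comes back at 10. The metathesis is run alone and dihydrofuran 9 is isolated on base-washed silica. C5 is then set without acid by homogeneous hydrogenation with [Ir(cod)(PCy3)(py)]PF6 under H2 in CH2Cl2. The cationic iridium centre is expected to bind the methoxymethoxy oxygens on C3 and to deliver both hydrogens to that face, which gives the same C5 configuration by directed delivery instead of stereoelectronic hydride attack. This fallback makes no compound outside the list (F0).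

**Step 4.** Carbonyl methylenation of the hindered α-alkoxy ester may stay incomplete at the temperature needed to generate the titanium methylidene, and the enol ether may hydrolyse during isolation.

The fallback sets out from 7 and comes back at 10, without an isolated enol ether. The reduced titanium ethylidene reagent made from TiCl4, Zn, PbCl2 (cat.), TMEDA and CH3CHBr2 (THF–CH2Cl2, 65 °C) should exchange onto the vinyl group with loss of propene. The tethered titanium alkylidene then olefinates the ester carbonyl (olefinic ester cyclisation), closing the same C4–C5 bond and giving dihydrofuran 9 directly. Compound 9 is reduced with Et3SiH and CF3CO2H as in the second stage of step 5. This fallback makes no compound outside the list (F0).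

**Step 8.** Magnesium halide may open the oxirane with bromide, or the neighbouring ring oxygen may participate, faster than copper-mediated C–C bond formation.

The fallback sets out from 12 (and 13) and comes back at 15, using a sulfone-stabilised carbanion in place of the organometallic. Bromide 13 and PhSO2Na in DMF should give (oct-7-en-1-ylsulfonyl)benzene F1. Its lithio derivative (n-BuLi, THF–HMPA, −78 °C) opens 12 at the terminal carbon without a Lewis acid and gives (1R)-1-[(2R,4S,5S)-4-(methoxymethoxy)-5-pentyloxolan-2-yl]-3-(phenylsulfonyl)dec-9-en-1-ol F2, whose epimers at the sulfonyl carbon are of no consequence. Reductive desulfonylation with Mg in MeOH then gives 15.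

Further compounds
F0 | step 5 | none | none
F0 | step 4 | none | none
F1 | step 8 | (oct-7-en-1-ylsulfonyl)benzene | C=CCCCCCCS(=O)(=O)c1ccccc1
F2 | step 8 | (1R)-1-[(2R,4S,5S)-4-(methoxymethoxy)-5-pentyloxolan-2-yl]-3-(phenylsulfonyl)dec-9-en-1-ol | CCCCC[C@@H]1O[C@H](C[C@@H]1OCOC)[C@H](O)CC(CCCCCC=C)S(=O)(=O)c1ccccc1
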